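Everything rests on removing the B3 and B5 methyl groups of ring B (the methyl benzoate ring: B1 CO2Me, B2 OH, B4 ester oxygen, B6 methyl) and putting bromine in their place. The feature exploited is that these two carbons flank the depside oxygen on B4 and lie ortho and para to the B2 hydroxyl, while ring A (the chlorinated acyl ring) has no ring hydrogen. The ester can therefore be made at an uncrowded B4 oxygen, and bromine can then enter only at B3 and B5. One twofold Negishi methylation forms both aryl–methyl bonds. Its precursor is the ring A dibenzyl-protected depside with bromine at B3 and B5 and a free B2 hydroxyl.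

Key step: step 6

Remark: potassium salts of the phenols and of the acid, and the boron aryloxides of the last step, revert to the numbered compounds on work-up and carry no numbers of their own; the methylzinc phenoxides of step 6 are numbered because the coupling takes place on them. All compounds are achiral.

Step 1
Reactants: 1 methyl 2,4-dihydroxy-3,6-dimethylbenzoate (atraric acid)
Product: 2 methyl 5-chloro-2,4-dihydroxy-3,6-dimethylbenzoate
Conditions: SO2Cl2 (1.05 equiv), Et2O, 0 °C to rt
Reagents that add atoms: sulfuryl chloride, O=S(=O)(Cl)Cl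
Why: Electrophilic aromatic chlorination should occur at C5, the only unsubstituted ring carbon, which is activated by the ortho 4-hydroxyl and the para 2-hydroxyl, and one equivalent of reagent limits over-chlorination.

Step 2
Reactants: 2 methyl 5-chloro-2,4-dihydroxy-3,6-dimethylbenzoate
Product: 3 methyl 2,4-bis(benzyloxy)-5-chloro-3,6-dimethylbenzoate
Conditions: BnBr (2.5 equiv), K2CO3, DMF, 60 °C
Reagents that add atoms: benzyl bromide, BrCc1ccccc1
Why: Williamson ether synthesis in warm DMF should alkylate both phenoxides, the hydrogen-bonded 2-hydroxyl included, while the methyl ester and the aryl chloride stay untouched.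

Step 3
Reactants: 3 methyl 2,4-bis(benzyloxy)-5-chloro-3,6-dimethylbenzoate
Product: 4 2,4-bis(benzyloxy)-5-chloro-3,6-dimethylbenzoic acid
Conditions: KOH, DMSO–H2O (4:1), 90 °C; then 1 M HCl
Reagents that add atoms: potassium hydroxide, [K+].[OH-]
Why: Saponification of the di-ortho-substituted methyl ester should proceed with the poorly solvated hydroxide of aqueous DMSO at elevated temperature, conditions to which aryl benzyl ethers and a chloride on an electron-rich ring are inert.

Step 4
Reactants: 4 2,4-bis(benzyloxy)-5-chloro-3,6-dimethylbenzoic acid; 5 methyl orsellinate (methyl 2,4-dihydroxy-6-methylbenzoate)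
Product: 7 methyl 4-{[2,4-bis(benzyloxy)-5-chloro-3,6-dimethylbenzoyl]oxy}-2-hydroxy-6-methylbenzoate, via 2,4-bis(benzyloxy)-5-chloro-3,6-dimethylbenzoyl chloride 6 (not isolated)
Conditions: (COCl)2, cat. DMF, CH2Cl2, 0 °C to rt, evaporate; then 5 (1.1 equiv), Et3N, cat. DMAP, CH2Cl2, 0 °C to rt
Reagents that add atoms: none
Why: Acid chloride formation followed by DMAP-catalysed acylation should give the depside at the B4 oxygen, because the 4-hydroxyl of methyl orsellinate is free and the more acidic one whereas the 2-hydroxyl is hydrogen-bonded to the ester, and because B3 and B5 still carry only hydrogen at this stage.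

Step 5
Reactants: 7 methyl 4-{[2,4-bis(benzyloxy)-5-chloro-3,6-dimethylbenzoyl]oxy}-2-hydroxy-6-methylbenzoate
Product: 8 methyl 4-{[2,4-bis(benzyloxy)-5-chloro-3,6-dimethylbenzoyl]oxy}-3,5-dibromo-2-hydroxy-6-methylbenzoate
Conditions: Br2 (2.3 equiv), NaOAc, AcOH–CH2Cl2 (1:1), rt, dark; aq Na2S2O3
Reagents that add atoms: bromine, BrBr
Why: Electrophilic aromatic bromination should take place only at B3 (ortho) and B5 (para) to the free B2 hydroxyl, since ring A is fully substituted and the phenyl rings of the benzyl ethers are not activated, while NaOAc removes HBr so that the benzyl ethers survive.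

Step 6
Reactants: 8 methyl 4-{[2,4-bis(benzyloxy)-5-chloro-3,6-dimethylbenzoyl]oxy}-3,5-dibromo-2-hydroxy-6-methylbenzoate
Product: 11 methyl 4-{[2,4-bis(benzyloxy)-5-chloro-3,6-dimethylbenzoyl]oxy}-2-hydroxy-3,5,6-trimethylbenzoate, via methylzinc phenoxide of the dibromo depside 9 (not isolated), via methylzinc phenoxide of the trimethyl depside 10 (not isolated)
Conditions: Me2Zn (2 M in toluene, 5 equiv), PdCl2(dppf)·CH2Cl2 (10 mol %), 1,4-dioxane, 90 °C, sealed tube; then 1 M HCl, 0 °C
Reagents that add atoms: dimethylzinc, C[Zn]C
Why: Twofold Negishi cross-coupling: dimethylzinc first converts the B2 hydroxyl into methylzinc phenoxide 9 and reduces PdCl2(dppf) to zerovalent palladium, which inserts into each C–Br bond; methyl then passes from zinc to divalent palladium and reductive elimination forms the B3–CH3 and B5–CH3 bonds one after the other, giving 10, which the acidic quench converts into 11. The closest known reaction type is the palladium-catalysed methylation of hindered aryl bromides with dimethylzinc, which tolerates acidic O–H groups when excess reagent is used. No ring is closed and no stereocentre is formed. The step needs selectivity for the two C–Br bonds over the ring A C–Cl bond and over both esters: the dppf catalyst does not insert into the stronger C–Cl bond on the electron-rich, fully substituted ring A, and dimethylzinc does not add to esters. Methyl is small enough to be delivered to carbons that already flank the B4 ester oxygen, which is why the ester bond was made earlier, when B4 had only hydrogen neighbours.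

Step 7
Reactants: 11 methyl 4-{[2,4-bis(benzyloxy)-5-chloro-3,6-dimethylbenzoyl]oxy}-2-hydroxy-3,5,6-trimethylbenzoate
Product: 12 methyl 4-[(5-chloro-2,4-dihydroxy-3,6-dimethylbenzoyl)oxy]-2-hydroxy-3,5,6-trimethylbenzoate (target CNP0198502.0)
Conditions: BCl3 (1 M in CH2Cl2, 5 equiv), C6HMe5 (6 equiv), CH2Cl2, −78 to −40 °C; then H2O
Reagents that add atoms: none
Why: Lewis-acid debenzylation should free both ring A hydroxyls, because BCl3 ionises the aryl benzyl ethers and pentamethylbenzene traps the benzyl cations by Friedel–Crafts alkylation, so that no ring is C-benzylated and the methyl ester, the depside ester and the aryl chloride remain intact at low temperature.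

Compound list
1 | methyl 2,4-dihydroxy-3,6-dimethylbenzoate (atraric acid, commercial) | COC(=O)c1c(C)cc(O)c(C)c1O | starting material
2 | methyl 5-chloro-2,4-dihydroxy-3,6-dimethylbenzoate | COC(=O)c1c(C)c(Cl)c(O)c(C)c1O | intermediate
3 | methyl 2,4-bis(benzyloxy)-5-chloro-3,6-dimethylbenzoate | COC(=O)c1c(C)c(Cl)c(OCc2ccccc2)c(C)c1OCc1ccccc1 | intermediate
4 | 2,4-bis(benzyloxy)-5-chloro-3,6-dimethylbenzoic acid | OC(=O)c1c(C)c(Cl)c(OCc2ccccc2)c(C)c1OCc1ccccc1 | intermediate
5 | methyl orsellinate (methyl 2,4-dihydroxy-6-methylbenzoate) | COC(=O)c1c(C)cc(O)cc1O | starting material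
6 | 2,4-bis(benzyloxy)-5-chloro-3,6-dimethylbenzoyl chloride (formed in the flask, not isolated) | O=C(Cl)c1c(C)c(Cl)c(OCc2ccccc2)c(C)c1OCc1ccccc1 | intermediate
7 | methyl 4-{[2,4-bis(benzyloxy)-5-chloro-3,6-dimethylbenzoyl]oxy}-2-hydroxy-6-methylbenzoate | COC(=O)c1c(C)cc(OC(=O)c2c(C)c(Cl)c(OCc3ccccc3)c(C)c2OCc2ccccc2)cc1O | intermediate
8 | methyl 4-{[2,4-bis(benzyloxy)-5-chloro-3,6-dimethylbenzoyl]oxy}-3,5-dibromo-2-hydroxy-6-methylbenzoate | COC(=O)c1c(C)c(Br)c(OC(=O)c2c(C)c(Cl)c(OCc3ccccc3)c(C)c2OCc2ccccc2)c(Br)c1O | intermediate
9 | methylzinc phenoxide of 8, B2–O–ZnCH3 (formed in the flask, not isolated) | COC(=O)c1c(C)c(Br)c(OC(=O)c2c(C)c(Cl)c(OCc3ccccc3)c(C)c2OCc2ccccc2)c(Br)c1O[Zn]C | intermediate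
10 | methylzinc phenoxide of 11, B2–O–ZnCH3 (formed in the flask, not isolated) | COC(=O)c1c(C)c(C)c(OC(=O)c2c(C)c(Cl)c(OCc3ccccc3)c(C)c2OCc2ccccc2)c(C)c1O[Zn]C | intermediate
11 | methyl 4-{[2,4-bis(benzyloxy)-5-chloro-3,6-dimethylbenzoyl]oxy}-2-hydroxy-3,5,6-trimethylbenzoate | COC(=O)c1c(C)c(C)c(OC(=O)c2c(C)c(Cl)c(OCc3ccccc3)c(C)c2OCc2ccccc2)c(C)c1O | intermediate
12 | methyl 4-[(5-chloro-2,4-dihydroxy-3,6-dimethylbenzoyl)oxy]-2-hydroxy-3,5,6-trimethylbenzoate | COC(=O)c1c(C)c(C)c(OC(=O)c2c(C)c(Cl)c(O)c(C)c2O)c(C)c1O | target

Total step count: 7. Longest linear sequence: 7 steps (1 to 12); methyl orsellinate 5 enters at step 4.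

Steps most likely to fail

Step 6. Oxidative addition may stall at the second C–Br bond, which is flanked on both sides and sits on an electron-rich zinc phenoxide. Protodebromination, or acyl transfer from the activated dibromoaryl ester to the phenoxide, could then compete. The fallback sets out from 8 and removes the phenoxide before the coupling. The B2 hydroxyl is capped with BnBr and K2CO3 in DMF at rt to give methyl 2-(benzyloxy)-4-{[2,4-bis(benzyloxy)-5-chloro-3,6-dimethylbenzoyl]oxy}-3,5-dibromo-6-methylbenzoate F1. A neutral twofold Stille methylation (SnMe4, PdCl2(PPh3)2, DMF, 110 °C, sealed tube) should then give methyl 2-(benzyloxy)-4-{[2,4-bis(benzyloxy)-5-chloro-3,6-dimethylbenzoyl]oxy}-3,5,6-trimethylbenzoate F2. BCl3 with pentamethylbenzene, as in step 7, should remove all three benzyl groups, so the fallback comes back to the route at 12.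

Step 5. The second bromination may be slow on a ring that carries two ester groups. Longer exposure to bromine and HBr invites loss of a benzyl ether or benzylic bromination. The fallback sets out from 5 and reverses the order of bromination and acylation. Methyl orsellinate 5 is dibrominated first (Br2, NaOAc, AcOH, rt), which is easy on the free resorcinol, to give methyl 3,5-dibromo-2,4-dihydroxy-6-methylbenzoate F3. Its 4-hydroxyl, the more acidic one between the two bromines, is then acylated with acid chloride 6 (made from 4 with (COCl)2 and cat. DMF; Et3N, cat. DMAP, CH2Cl2, rt to 40 °C). The fallback comes back to the route at 8.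

Step 4. Acyl transfer from the di-ortho-substituted acid chloride may be slow, so that acylation at the B2 oxygen, double acylation or hydrolysis of the acid chloride competes. The fallback sets out from 4 and 5 and uses an acid-promoted, base-free condensation with trifluoroacetic anhydride in toluene at rt. The acid is converted in the flask into 2,4-bis(benzyloxy)-5-chloro-3,6-dimethylbenzoic trifluoroacetic anhydride F4. The two ortho substituents favour its ionisation to an acylium ion, which the free 4-hydroxyl of 5 should capture. The fallback comes back to the route at 7.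

Further compounds
F1 | step 6 | methyl 2-(benzyloxy)-4-{[2,4-bis(benzyloxy)-5-chloro-3,6-dimethylbenzoyl]oxy}-3,5-dibromo-6-methylbenzoate | COC(=O)c1c(C)c(Br)c(OC(=O)c2c(C)c(Cl)c(OCc3ccccc3)c(C)c2OCc2ccccc2)c(Br)c1OCc1ccccc1
F2 | step 6 | methyl 2-(benzyloxy)-4-{[2,4-bis(benzyloxy)-5-chloro-3,6-dimethylbenzoyl]oxy}-3,5,6-trimethylbenzoate | COC(=O)c1c(C)c(C)c(OC(=O)c2c(C)c(Cl)c(OCc3ccccc3)c(C)c2OCc2ccccc2)c(C)c1OCc1ccccc1
F3 | step 5 | methyl 3,5-dibromo-2,4-dihydroxy-6-methylbenzoate | COC(=O)c1c(C)c(Br)c(O)c(Br)c1O
F4 | step 4 | 2,4-bis(benzyloxy)-5-chloro-3,6-dimethylbenzoic trifluoroacetic anhydride | O=C(OC(=O)C(F)(F)F)c1c(C)c(Cl)c(OCc2ccccc2)c(C)c1OCc1ccccc1
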